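## Plan

1. **Cuts.** C2–Br and C8–Br go back to C–O (PMB ether, silyl ether), C4–Cl and C6–Cl to an anti-1,3-diol, and the C4 carbinol to a ketone. The ring bond C5–C6 is then cut as an aldol, followed by C3–C4 (acetyl unit as a 1-ethoxyvinyl cuprate), C7–C8 (chloroformate) and C3–C7 (dibromo-olefination). This leaves D-pantolactone, which supplies C3, C2, C1 with both methyls, and C6.
2. **Enabling feature.** C5 is the only CH2 of the ring and sits between the chlorine-bearing C4 and C6. That 1,3-pattern is an aldol retron (C4 methyl ketone plus C6 aldehyde). C6 hangs on quaternary C1 and C3 is an alkene carbon, so only one enolate and one acceptor exist.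
3. **Forward order.** The chain C6–C1–C2–C3(=C7–C8)–C4–C5 is assembled first, the single six-membered ring closes in the key step, and the halogens come last (Cl at C4 and C6, then Br at C8, then Br at C2).
4. **Stereochemistry.** C2 comes from D-pantolactone and is inverted by bromide at the end. The alkene geometry comes from syn-carbocupration of an alkynoate. C6 is set by magnesium chelation in the aldol and C4 by C6-hydroxyl-directed reduction; both are then inverted by chloride.

Key step: step 11

Remark on the chemistry: atom labels C1–C8 are those of the target (C1 = CMe2, C2 = CHBr, C3 = ring alkene carbon, C4 = CHCl, C5 = CH2, C6 = CHCl, C7 = alkene CH, C8 = CH2Br) and are used for every intermediate. The acetal carbon in 3–13 is assumed to take the thermodynamic configuration (aryl equatorial); it is removed in step 9.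

## Route

Step 1
Reactants: 1 D-(−)-pantolactone, (3R)-3-hydroxy-4,4-dimethyloxolan-2-one
Product: 2 (2R)-3,3-dimethylbutane-1,2,4-triol
Conditions: LiAlH4, THF, 0 °C → reflux; aq. NaOH work-up
Reagents that add atoms: none
Why: LiAlH4 reduction of a lactone to the diol; the carbinol centre (later C2) is not touched and keeps the configuration of the chiral pool.

Step 2
Reactants: 2 (2R)-3,3-dimethylbutane-1,2,4-triol
Product: 3 [(2R,4R)-2-(4-methoxyphenyl)-5,5-dimethyl-1,3-dioxan-4-yl]methanol
Conditions: 4-MeOC6H4CH(OMe)2, CSA (cat.), CH2Cl2, rt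
Reagents that add atoms: 4-methoxybenzaldehyde dimethyl acetal, COC(OC)c1ccc(OC)cc1
Why: Acid-catalysed transacetalisation under thermodynamic control should select the six-membered 5,5-dimethyl-1,3-dioxane across the C2 and C6 oxygens with the aryl group equatorial (cis to the CH2OH arm), leaving the primary C3 hydroxyl free.

Step 3
Reactants: 3 [(2R,4R)-2-(4-methoxyphenyl)-5,5-dimethyl-1,3-dioxan-4-yl]methanol
Product: 4 (2R,4R)-2-(4-methoxyphenyl)-5,5-dimethyl-1,3-dioxane-4-carbaldehyde
Conditions: (COCl)2, DMSO, CH2Cl2, −78 °C; Et3N, −78 → 0 °C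
Reagents that add atoms: none
Why: Swern oxidation at low temperature gives the α-alkoxy aldehyde without epimerising C2 and without acid that would open the acetal.

Step 4
Reactants: 4 (2R,4R)-2-(4-methoxyphenyl)-5,5-dimethyl-1,3-dioxane-4-carbaldehyde
Product: 5 (2R,4S)-4-(2,2-dibromoethenyl)-2-(4-methoxyphenyl)-5,5-dimethyl-1,3-dioxane
Conditions: CBr4, PPh3, Et3N, CH2Cl2, 0 °C
Reagents that add atoms: carbon tetrabromide, BrC(Br)(Br)Br
Why: First stage of the Corey–Fuchs reaction (Wittig-type dibromo-olefination), which adds C7; the amine buffer protects the acetal.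

Step 5
Reactants: 5 (2R,4S)-4-(2,2-dibromoethenyl)-2-(4-methoxyphenyl)-5,5-dimethyl-1,3-dioxane
Product: 7 methyl 3-[(2R,4S)-2-(4-methoxyphenyl)-5,5-dimethyl-1,3-dioxan-4-yl]prop-2-ynoate, via lithium acetylide 6 (not isolated)
Conditions: n-BuLi (2.2 equiv), THF, −78 °C; ClCO2Me, −78 → 0 °C
Reagents that add atoms: methyl chloroformate, COC(=O)Cl
Why: Second stage of the Corey–Fuchs reaction (bromine–lithium exchange, rearrangement to the lithium acetylide) with C-acylation by the chloroformate, which adds C8 at the ester level.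

Step 6
Reactants: 7 methyl 3-[(2R,4S)-2-(4-methoxyphenyl)-5,5-dimethyl-1,3-dioxan-4-yl]prop-2-ynoate; 8 ethyl vinyl ether
Product: 11 methyl (2E)-4-ethoxy-3-[(2R,4R)-2-(4-methoxyphenyl)-5,5-dimethyl-1,3-dioxan-4-yl]penta-2,4-dienoate, via 1-ethoxyvinyllithium 9 (not isolated), via lithium bis(1-ethoxyvinyl)cuprate 10 (not isolated)
Conditions: 8, t-BuLi, THF, −78 → 0 °C; CuBr·SMe2, −78 °C; then 7, −78 °C; MeOH, −78 °C, then aq. NH4Cl
Reagents that add atoms: none
Why: Conjugate syn-carbocupration of a 2-alkynoate by a Gilman cuprate at −78 °C puts the 1-ethoxyvinyl group (C4, C5) on C3 and copper on C7 on the same side; protonation of the vinylcopper with retention should leave the C2-bearing dioxane cis to C8 and the masked acetyl group trans to it, the alkene geometry of the target.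

Step 7
Reactants: 11 methyl (2E)-4-ethoxy-3-[(2R,4R)-2-(4-methoxyphenyl)-5,5-dimethyl-1,3-dioxan-4-yl]penta-2,4-dienoate
Product: 12 (2E)-4-ethoxy-3-[(2R,4R)-2-(4-methoxyphenyl)-5,5-dimethyl-1,3-dioxan-4-yl]penta-2,4-dien-1-ol
Conditions: i-Bu2AlH (2.2 equiv), CH2Cl2, −78 °C; aq. KNaC4H4O6
Reagents that add atoms: none
Why: 1,2-Reduction of the conjugated ester by i-Bu2AlH at −78 °C; at this temperature the acetal and the enol ether should remain intact.

Step 8
Reactants: 12 (2E)-4-ethoxy-3-[(2R,4R)-2-(4-methoxyphenyl)-5,5-dimethyl-1,3-dioxan-4-yl]penta-2,4-dien-1-ol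
Product: 13 tert-butyl{[(2E)-4-ethoxy-3-[(2R,4R)-2-(4-methoxyphenyl)-5,5-dimethyl-1,3-dioxan-4-yl]penta-2,4-dien-1-yl]oxy}dimethylsilane
Conditions: TBSCl, imidazole, DMF, 0 °C → rt
Reagents that add atoms: tert-butyldimethylsilyl chloride, CC(C)(C)[Si](C)(C)Cl
Why: Standard silylation of the primary allylic C8 hydroxyl under basic conditions that the acid-labile enol ether and acetal tolerate.

Step 9
Reactants: 13 tert-butyl{[(2E)-4-ethoxy-3-[(2R,4R)-2-(4-methoxyphenyl)-5,5-dimethyl-1,3-dioxan-4-yl]penta-2,4-dien-1-yl]oxy}dimethylsilane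
Product: 14 (3R,4E)-6-[(tert-butyldimethylsilyl)oxy]-4-(1-ethoxyethenyl)-3-[(4-methoxyphenyl)methoxy]-2,2-dimethylhex-4-en-1-ol
Conditions: i-Bu2AlH (3 equiv), CH2Cl2, −78 → 0 °C; aq. KNaC4H4O6
Reagents that add atoms: none
Why: Reductive opening of a 4-methoxybenzylidene acetal by i-Bu2AlH: aluminium binds the less hindered primary C6 oxygen, that C–O bond ionises and hydride reduces the oxocarbenium ion, so the PMB group should stay on the secondary C2 oxygen while the C6 hydroxyl is freed.

Step 10
Reactants: 14 (3R,4E)-6-[(tert-butyldimethylsilyl)oxy]-4-(1-ethoxyethenyl)-3-[(4-methoxyphenyl)methoxy]-2,2-dimethylhex-4-en-1-ol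
Product: 16 (3R,4E)-4-acetyl-6-[(tert-butyldimethylsilyl)oxy]-3-[(4-methoxyphenyl)methoxy]-2,2-dimethylhex-4-enal, via ethoxydienyl aldehyde 15 (not isolated)
Conditions: SO3·pyridine, DMSO, i-Pr2NEt, CH2Cl2, 0 °C; then 0.5 M aq. oxalic acid, THF, 0 °C
Reagents that add atoms: water, O
Why: Parikh–Doering oxidation converts the neopentyl alcohol into the non-enolisable C6 aldehyde in a basic medium that spares the enol ether; dilute acid then hydrolyses the 2-ethoxydiene (protonation at C5) to the C4 methyl ketone.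

Step 11
Reactants: 16 (3R,4E)-4-acetyl-6-[(tert-butyldimethylsilyl)oxy]-3-[(4-methoxyphenyl)methoxy]-2,2-dimethylhex-4-enal
Product: 17 (2E,3R,5R)-2-[2-[(tert-butyldimethylsilyl)oxy]ethylidene]-5-hydroxy-3-[(4-methoxyphenyl)methoxy]-4,4-dimethylcyclohexan-1-one (C2 ether and C6 hydroxyl cis)
Conditions: MgBr2·OEt2 (3 equiv), i-Pr2NEt (3.5 equiv), CH2Cl2, −20 → 0 °C; aq. NaH2PO4/Na2HPO4 (pH 7)
Reagents that add atoms: none
Why: MgBr2 bound to the C4 carbonyl acidifies the C5 methyl so that i-Pr2NEt can remove a proton (soft enolisation), and the magnesium enolate adds to the C6 aldehyde to form C5–C6. The closest known reaction type is the magnesium halide/amine soft-enolisation aldol addition of ketones and thioesters, run here intramolecularly as the aldol cyclisation of a keto aldehyde. The one ring, the six-membered carbocycle C1–C6, closes in the 6-(enolendo)-exo-trig mode. The new stereocentre C6 is controlled by a magnesium ion bridging the C2 ether oxygen and the aldehyde oxygen; the bridge exists only when both oxygens are axial on the same face of the forming chair, an arrangement that allylic 1,3-strain between C8 and the C2 substituent already favours, so the C6 hydroxyl should arise cis to the C2 ether (6R). The step needs site-selective enolisation (C5 methyl, not the C8 methylene) and a single aldol pathway: the hindered amine with fast intramolecular capture should secure the first, and the substrate secures the second, because the aldehyde sits on quaternary C1 and C3 is an alkene carbon. Dehydration and retro-aldol should be held back by the chelated magnesium aldolate, the low temperature and the buffered quench, and 17 is taken on at once.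

Step 12
Reactants: 17 (2E,3R,5R)-2-[2-[(tert-butyldimethylsilyl)oxy]ethylidene]-5-hydroxy-3-[(4-methoxyphenyl)methoxy]-4,4-dimethylcyclohexan-1-one
Product: 18 (1R,3R,5R,6Z)-6-[2-[(tert-butyldimethylsilyl)oxy]ethylidene]-5-[(4-methoxyphenyl)methoxy]-4,4-dimethylcyclohexane-1,3-diol (C4 hydroxyl trans to C6 hydroxyl)
Conditions: Me4NBH(OAc)3, MeCN/AcOH (1:1), −30 °C
Reagents that add atoms: none
Why: Hydroxyl-directed reduction of the Evans–Saksena type: the axial C6 hydroxyl exchanges onto boron and delivers hydride to the C4 carbonyl from its own face, so the new C4 hydroxyl should be trans to the C6 hydroxyl (anti-1,3-diol), with 1,2-reduction of the enone.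

Step 13
Reactants: 18 (1R,3R,5R,6Z)-6-[2-[(tert-butyldimethylsilyl)oxy]ethylidene]-5-[(4-methoxyphenyl)methoxy]-4,4-dimethylcyclohexane-1,3-diol
Product: 19 (2R,3E,4S,6S)-3-[2-[(tert-butyldimethylsilyl)oxy]ethylidene]-4,6-dichloro-2-[(4-methoxyphenyl)methoxy]-1,1-dimethylcyclohexane
Conditions: PPh3, NCS (premixed), THF, 0 → 45 °C
Reagents that add atoms: N-chlorosuccinimide, O=C1CCC(=O)N1Cl
Why: Appel-type deoxychlorination: each hydroxyl becomes an alkoxyphosphonium ion that chloride displaces by SN2, so C4 and C6 are both inverted to the chloride configurations of the target; the PMB and silyl ethers should survive the neutral conditions.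

Step 14
Reactants: 19 (2R,3E,4S,6S)-3-[2-[(tert-butyldimethylsilyl)oxy]ethylidene]-4,6-dichloro-2-[(4-methoxyphenyl)methoxy]-1,1-dimethylcyclohexane
Product: 20 (2R,3E,4S,6S)-3-(2-bromoethylidene)-4,6-dichloro-2-[(4-methoxyphenyl)methoxy]-1,1-dimethylcyclohexane
Conditions: Ph3PBr2, CH2Cl2, 0 °C → rt
Reagents that add atoms: dibromotriphenylphosphorane, BrP(Br)(c1ccccc1)(c1ccccc1)c1ccccc1
Why: Ph3PBr2 converts a primary silyl ether directly into the bromide (silyl transfer to bromide, alkoxyphosphonium ion, SN2 at the unhindered allylic CH2); brominating C8 first removes a nucleophilic oxygen that could otherwise cyclise onto C2 later.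

Step 15
Reactants: 20 (2R,3E,4S,6S)-3-(2-bromoethylidene)-4,6-dichloro-2-[(4-methoxyphenyl)methoxy]-1,1-dimethylcyclohexane
Product: 21 (1R,3S,5S,6E)-6-(2-bromoethylidene)-3,5-dichloro-2,2-dimethylcyclohexan-1-ol
Conditions: DDQ, CH2Cl2/aq. NaH2PO4/Na2HPO4 (pH 7) 10:1, 0 °C
Reagents that add atoms: none
Why: Oxidative cleavage of the PMB ether by DDQ under buffered neutral conditions that the alkyl chlorides and the allylic bromide should tolerate; C2 is not touched.

Step 16
Reactants: 21 (1R,3S,5S,6E)-6-(2-bromoethylidene)-3,5-dichloro-2,2-dimethylcyclohexan-1-ol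
Product: 22 (2S,3Z,4S,6S)-2-bromo-3-(2-bromoethylidene)-4,6-dichloro-1,1-dimethylcyclohexane (CNP0137413.1)
Conditions: PPh3/CBr4 (premixed), CH2Cl2, −20 → 0 °C
Reagents that add atoms: carbon tetrabromide, BrC(Br)(Br)Br
Why: Appel bromination: the C2 alkoxyphosphonium ion is displaced by bromide with inversion, turning the C2 oxygen that was cis to the C6 oxygen into the C2 bromine cis to the C6 chlorine; premixing leaves no free phosphine to attack the allylic bromide.

## Compound list

1 | D-(−)-pantolactone, (3R)-3-hydroxy-4,4-dimethyloxolan-2-one | CC1(C)COC(=O)[C@@H]1O | starting material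
2 | (2R)-3,3-dimethylbutane-1,2,4-triol | OC[C@H](O)C(C)(C)CO | intermediate
3 | [(2R,4R)-2-(4-methoxyphenyl)-5,5-dimethyl-1,3-dioxan-4-yl]methanol | OC[C@@H]1O[C@H](c2ccc(OC)cc2)OCC1(C)C | intermediate
4 | (2R,4R)-2-(4-methoxyphenyl)-5,5-dimethyl-1,3-dioxane-4-carbaldehyde | O=C[C@@H]1O[C@H](c2ccc(OC)cc2)OCC1(C)C | intermediate
5 | (2R,4S)-4-(2,2-dibromoethenyl)-2-(4-methoxyphenyl)-5,5-dimethyl-1,3-dioxane | BrC(Br)=C[C@@H]1O[C@H](c2ccc(OC)cc2)OCC1(C)C | intermediate
6 | lithium acetylide of the dioxane (C3≡C7–Li) | [Li]C#C[C@@H]1O[C@H](c2ccc(OC)cc2)OCC1(C)C | intermediate (not isolated)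
7 | methyl 3-[(2R,4S)-2-(4-methoxyphenyl)-5,5-dimethyl-1,3-dioxan-4-yl]prop-2-ynoate | COC(=O)C#C[C@@H]1O[C@H](c2ccc(OC)cc2)OCC1(C)C | intermediate
8 | ethyl vinyl ether | C=COCC | starting material
9 | 1-ethoxyvinyllithium | [Li]C(=C)OCC | intermediate (not isolated)
10 | lithium bis(1-ethoxyvinyl)cuprate, Li[Cu(C(OEt)=CH2)2] | [Li+].C=C(OCC)[Cu-]C(=C)OCC | intermediate (not isolated)
11 | methyl (2E)-4-ethoxy-3-[(2R,4R)-2-(4-methoxyphenyl)-5,5-dimethyl-1,3-dioxan-4-yl]penta-2,4-dienoate | COC(=O)/C=C(/C(=C)OCC)[C@@H]1O[C@H](c2ccc(OC)cc2)OCC1(C)C | intermediate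
12 | (2E)-4-ethoxy-3-[(2R,4R)-2-(4-methoxyphenyl)-5,5-dimethyl-1,3-dioxan-4-yl]penta-2,4-dien-1-ol | OC/C=C(/C(=C)OCC)[C@@H]1O[C@H](c2ccc(OC)cc2)OCC1(C)C | intermediate
13 | tert-butyl{[(2E)-4-ethoxy-3-[(2R,4R)-2-(4-methoxyphenyl)-5,5-dimethyl-1,3-dioxan-4-yl]penta-2,4-dien-1-yl]oxy}dimethylsilane | CC(C)(C)[Si](C)(C)OC/C=C(/C(=C)OCC)[C@@H]1O[C@H](c2ccc(OC)cc2)OCC1(C)C | intermediate
14 | (3R,4E)-6-[(tert-butyldimethylsilyl)oxy]-4-(1-ethoxyethenyl)-3-[(4-methoxyphenyl)methoxy]-2,2-dimethylhex-4-en-1-ol | CC(C)(C)[Si](C)(C)OC/C=C(/C(=C)OCC)[C@H](OCc1ccc(OC)cc1)C(C)(C)CO | intermediate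
15 | (3S,4E)-6-[(tert-butyldimethylsilyl)oxy]-4-(1-ethoxyethenyl)-3-[(4-methoxyphenyl)methoxy]-2,2-dimethylhex-4-enal | CC(C)(C)[Si](C)(C)OC/C=C(/C(=C)OCC)[C@H](OCc1ccc(OC)cc1)C(C)(C)C=O | intermediate (not isolated)
16 | (3R,4E)-4-acetyl-6-[(tert-butyldimethylsilyl)oxy]-3-[(4-methoxyphenyl)methoxy]-2,2-dimethylhex-4-enal (keto aldehyde, key-step precursor) | CC(=O)/C(=C/CO[Si](C)(C)C(C)(C)C)[C@H](OCc1ccc(OC)cc1)C(C)(C)C=O | intermediate
17 | (2E,3R,5R)-2-[2-[(tert-butyldimethylsilyl)oxy]ethylidene]-5-hydroxy-3-[(4-methoxyphenyl)methoxy]-4,4-dimethylcyclohexan-1-one (key-step product) | CC1(C)[C@@H](OCc2ccc(OC)cc2)/C(=C\CO[Si](C)(C)C(C)(C)C)C(=O)C[C@H]1O | intermediate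
18 | (1R,3R,5R,6Z)-6-[2-[(tert-butyldimethylsilyl)oxy]ethylidene]-5-[(4-methoxyphenyl)methoxy]-4,4-dimethylcyclohexane-1,3-diol | CC1(C)[C@@H](OCc2ccc(OC)cc2)/C(=C\CO[Si](C)(C)C(C)(C)C)[C@H](O)C[C@H]1O | intermediate
19 | (2R,3E,4S,6S)-3-[2-[(tert-butyldimethylsilyl)oxy]ethylidene]-4,6-dichloro-2-[(4-methoxyphenyl)methoxy]-1,1-dimethylcyclohexane | CC1(C)[C@@H](OCc2ccc(OC)cc2)/C(=C\CO[Si](C)(C)C(C)(C)C)[C@@H](Cl)C[C@@H]1Cl | intermediate
20 | (2R,3E,4S,6S)-3-(2-bromoethylidene)-4,6-dichloro-2-[(4-methoxyphenyl)methoxy]-1,1-dimethylcyclohexane | CC1(C)[C@@H](OCc2ccc(OC)cc2)/C(=C\CBr)[C@@H](Cl)C[C@@H]1Cl | intermediate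
21 | (1R,3S,5S,6E)-6-(2-bromoethylidene)-3,5-dichloro-2,2-dimethylcyclohexan-1-ol | CC1(C)[C@@H](O)/C(=C\CBr)[C@@H](Cl)C[C@@H]1Cl | intermediate
22 | (2S,3Z,4S,6S)-2-bromo-3-(2-bromoethylidene)-4,6-dichloro-1,1-dimethylcyclohexane | CC1(C)[C@H](Br)/C(=C\CBr)[C@@H](Cl)C[C@@H]1Cl | target

## Step count and risks

Total step count: 16. Longest linear sequence: 16 steps from D-pantolactone (ethyl vinyl ether enters in step 6 without prior steps).

**Step 13 (double deoxychlorination).** At the neopentyl C6 centre, elimination toward C5 or methyl migration may outrun substitution. At the allylic C4 centre, chloride may attack C7 with allylic transposition. Under forcing conditions the C8 silyl ether may also be exchanged. The fallback separates the two carbinols and replaces the in-flask phosphonium leaving group at C6 by an isolated sulfonate. It sets out from 18: one equivalent of the PPh3/NCS reagent at −20 °C should chlorinate only the more accessible allylic C4 hydroxyl, giving (1R,3R,4E,5S)-4-[2-[(tert-butyldimethylsilyl)oxy]ethylidene]-5-chloro-3-[(4-methoxyphenyl)methoxy]-2,2-dimethylcyclohexan-1-ol F1. The C6 hydroxyl is then esterified with ClCH2SO2Cl/pyridine to the chloromethanesulfonate F2, and LiCl in DMF displaces it with inversion. The sequence comes back to the route at 19.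

**Step 16 (bromination at C2).** The activated neopentyl, allylic C2 position may ionise or suffer bromide attack at C7, giving loss of configuration or a transposed bromide; bromide may also exchange with the allylic C4 chloride. The fallback leaves the phosphonium ion-pair chemistry for a discrete sulfonate that is displaced by free bromide. It sets out from 21: Ms2O/pyridine at −20 °C (no chloride present) gives (1R,3S,5S,6E)-6-(2-bromoethylidene)-3,5-dichloro-2,2-dimethylcyclohexyl methanesulfonate F3, and LiBr in acetone displaces it by SN2 with inversion. The sequence comes back at 22.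

**Step 11 (aldol ring closure).** Deprotonation at C8 instead of C5 may scramble the alkene geometry or expel the C2 ether, the aldol may dehydrate under the amine, or facial control at C6 may be insufficient. The fallback forms the same C5–C6 bond without base, using the enol ether already present as the nucleophile in a Mukaiyama-type cyclisation. It sets out from 15, isolated in this variant after the oxidation of step 10 by a basic work-up. MgBr2·OEt2 in CH2Cl2 at −78 °C chelates the C2 ether and the C6 aldehyde, and the enol ether terminus C5 adds to give (1R,4E,5R)-4-[2-[(tert-butyldimethylsilyl)oxy]ethylidene]-3-ethoxy-5-[(4-methoxyphenyl)methoxy]-6,6-dimethylcyclohex-2-en-1-ol F4. Dilute aqueous oxalic acid hydrolyses its enol ether, and the sequence comes back at 17.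

## Further compounds

F1 | step 13 | (1R,3R,4E,5S)-4-[2-[(tert-butyldimethylsilyl)oxy]ethylidene]-5-chloro-3-[(4-methoxyphenyl)methoxy]-2,2-dimethylcyclohexan-1-ol | CC1(C)[C@@H](OCc2ccc(OC)cc2)/C(=C\CO[Si](C)(C)C(C)(C)C)[C@@H](Cl)C[C@H]1O
F2 | step 13 | chloromethanesulfonate of F1 at the C6 oxygen | CC1(C)[C@@H](OCc2ccc(OC)cc2)/C(=C\CO[Si](C)(C)C(C)(C)C)[C@@H](Cl)C[C@H]1OS(=O)(=O)CCl
F3 | step 16 | (1R,3S,5S,6E)-6-(2-bromoethylidene)-3,5-dichloro-2,2-dimethylcyclohexyl methanesulfonate | CC1(C)[C@@H](OS(C)(=O)=O)/C(=C\CBr)[C@@H](Cl)C[C@@H]1Cl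
F4 | step 11 | (1R,4E,5R)-4-[2-[(tert-butyldimethylsilyl)oxy]ethylidene]-3-ethoxy-5-[(4-methoxyphenyl)methoxy]-6,6-dimethylcyclohex-2-en-1-ol | CC1(C)[C@@H](OCc2ccc(OC)cc2)/C(=C\CO[Si](C)(C)C(C)(C)C)C(OCC)=C[C@H]1O
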